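## Retrosynthetic overview

1. The target is an olivil-type oxolane, O1–C2H2–C3(OH)(CH2Ar)–C4H(CH2OH)–C5H(aryl), whose benzyl arene carries an erythro guaiacylglycerol unit through an aryl ether. C2–C3 and C4–C5 are cut together, giving a C5–O1–C2 carbonyl-ylide unit and the C3=C4 bond of an (E)-enol ether that already carries the whole side chain.
2. Enabling feature: ring oxygen O1 lies between C5, which bears the electron-rich 4-oxy-3-methoxyphenyl ring (stabilises positive charge), and C2, a CH2 that can temporarily carry two ester groups (stabilise negative charge). The tertiary C3–O bond lets C3=C4 be an enol ether whose polarity matches this dipole.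
3. The ylide comes from a donor–acceptor oxirane (O-benzylvanillin, diallyl malonate, epoxidation). The enol ether comes from methyl homovanillate: aryloxyacetyl imide, magnesium-catalysed anti-aldol with O-benzylvanillin (erythro, 1R,2S), reduction, protection, β-keto ester, (E)-enol ether.
4. After the cycloaddition the two esters on C2 are removed (Pd deallylation/decarboxylation, then Barton decarboxylation), and one hydrogenolysis frees all six hydroxyl groups.
5. Ring formation: the three benzene rings are purchased; the oxolane is the only ring made (step 12).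

Key step: step 12

Remark (assumption): (4S)-4-benzyl-3-(2-chloroacetyl)-1,3-oxazolidin-2-one is treated as a catalogue compound; otherwise it is one N-acylation from (S)-4-benzyl-1,3-oxazolidin-2-one.

Remark (assumption): ligand L is 1,1'-(propane-1,3-diyl)bis[N-(2,6-diisopropylphenyl)piperidine-2-carboxamide 1-oxide], available in both enantiomeric series from (S)- or (R)-pipecolic acid; the series that delivers the 5S oxolane is used.

Shorthand used in names:
- BnV = 4-(benzyloxy)-3-methoxyphenyl.
- BOM = benzyloxymethyl (PhCH2OCH2–).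
- ArS = 3-methoxy-4-{[(1R,2S)-1-(BnV)-1,3-bis(BOM-oxy)propan-2-yl]oxy}phenyl.
- The oxolane is numbered O1, C2, C3 (carbon bearing the oxygen and the arylmethyl group), C4 (carbon bearing the CH2O group), C5 (aryl-bearing carbon), as in the oxolan-3-ol name of the target.

## Route

Step 1
Reactants: 1 methyl 2-(4-hydroxy-3-methoxyphenyl)acetate (methyl homovanillate); 2 (4S)-4-benzyl-3-(2-chloroacetyl)-1,3-oxazolidin-2-one
Product: 3 methyl 2-[4-{2-[(4S)-4-benzyl-2-oxo-1,3-oxazolidin-3-yl]-2-oxoethoxy}-3-methoxyphenyl]acetate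
Conditions: K2CO3, NaI (cat.), acetone, 55 °C
Reagents that add atoms: none
Why: Williamson O-alkylation of the phenoxide by the activated α-chloro imide (in situ Finkelstein) should be much faster than attack at the imide carbonyl.

Step 2
Reactants: 3 aryloxyacetyl imide; 4 4-(benzyloxy)-3-methoxybenzaldehyde (O-benzylvanillin)
Product: 6 (4S)-4-benzyl-3-[(2R,3R)-3-(BnV)-3-hydroxy-2-{2-methoxy-4-(2-methoxy-2-oxoethyl)phenoxy}propanoyl]-1,3-oxazolidin-2-one (anti-aldol adduct), via trimethylsilyl ether 5 (not isolated)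
Conditions: MgCl2 (20 mol%), Et3N, Me3SiCl, EtOAc, 23 °C; then 1 M HCl, THF, 0 °C
Reagents that add atoms: none
Why: Evans magnesium-halide-catalysed direct anti-aldol of an N-acyl oxazolidinone with a non-enolisable aromatic aldehyde; the chelated Z-enolate should be attacked on the face away from the benzyl group (boat transition state), which sets the aryloxy carbon and, anti to it, the carbinol carbon, and silylation prevents retro-aldol.

Step 3
Reactants: 6 anti-aldol adduct
Product: 7 methyl 2-[4-{[(1R,2S)-1-(BnV)-1,3-dihydroxypropan-2-yl]oxy}-3-methoxyphenyl]acetate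
Conditions: NaBH4, THF/H2O (3:1), 0 °C → rt
Reagents that add atoms: none
Why: Reductive cleavage of the N-acyl oxazolidinone by NaBH4 in aqueous THF should give the primary alcohol and leave the less electrophilic methyl ester and both stereocentres untouched.

Step 4
Reactants: 7 erythro diol
Product: 8 methyl 2-(ArS)acetate
Conditions: BOMCl, i-Pr2NEt, Bu4NI (cat.), CH2Cl2, 0 → 40 °C
Reagents that add atoms: benzyl chloromethyl ether (BOMCl), ClCOCc1ccccc1
Why: Acetal-type O-alkylation of both hydroxyl groups with a reactive chloromethyl ether under amine base should give base-stable ethers that fall off in the final hydrogenolysis.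

Step 5
Reactants: 8 methyl 2-(ArS)acetate
Product: 9 2-(ArS)acetic acid
Conditions: LiOH, THF/MeOH/H2O, rt; then 1 M HCl to pH 3, 0 °C
Reagents that add atoms: lithium hydroxide, [Li+].[OH-]
Why: Saponification of an unhindered methyl ester; BOM acetals and benzyl ethers are stable to hydroxide and to the brief cold acidification.

Step 6
Reactants: 9 2-(ArS)acetic acid; 10 potassium 3-methoxy-3-oxopropanoate (potassium methyl malonate)
Product: 12 methyl 4-(ArS)-3-oxobutanoate, via acyl imidazolide 11 (not isolated)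
Conditions: CDI, THF, rt; then 10, MgCl2, Et3N, THF, rt → 45 °C; dilute HCl work-up
Reagents that add atoms: none
Why: Masamune–Brooks decarboxylative Claisen condensation of the acyl imidazolide with the magnesium malonate half-ester should give the β-keto ester under neutral conditions.

Step 7
Reactants: 12 β-keto ester
Product: 13 methyl (2E)-4-(ArS)-3-(BOM-oxy)but-2-enoate
Conditions: NaH, THF/HMPA (4:1), 0 °C; then BOMCl, 0 °C → rt
Reagents that add atoms: benzyl chloromethyl ether (BOMCl), ClCOCc1ccccc1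
Why: O-alkylation of the β-keto ester enolate by a hard chloromethyl ether; the dissociated, W-shaped enolate in HMPA should place the new O-substituent trans to the ester, giving the E-enol ether.

Step 8
Reactants: 13 (E)-β-alkoxy enoate
Product: 14 (2E)-4-(ArS)-3-(BOM-oxy)but-2-en-1-ol
Conditions: i-Bu2AlH, CH2Cl2, −78 °C; aqueous KNaC4H4O6 work-up
Reagents that add atoms: none
Why: 1,2-Reduction of an α,β-unsaturated ester by i-Bu2AlH should give the allylic alcohol with the double-bond geometry retained; acetals and benzyl ethers are inert at −78 °C.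

Step 9
Reactants: 14 allylic alcohol
Product: 15 (2E)-1-(benzyloxy)-3-(BOM-oxy)-4-(ArS)but-2-ene (benzyl ether of 14)
Conditions: NaH, BnBr, Bu4NI (cat.), THF, 0 °C → rt
Reagents that add atoms: benzyl bromide, BrCc1ccccc1
Why: Williamson benzylation of the primary alkoxide under basic conditions, which the acid-labile enol ether tolerates.

Step 10
Reactants: 4 4-(benzyloxy)-3-methoxybenzaldehyde; 16 diallyl malonate (diprop-2-enyl propanedioate)
Product: 17 diallyl 2-[(BnV)methylidene]propanedioate
Conditions: piperidine (cat.), AcOH (cat.), toluene, reflux, Dean–Stark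
Reagents that add atoms: none
Why: Knoevenagel condensation of an aromatic aldehyde with a malonate, driven by azeotropic removal of water.

Step 11
Reactants: 17 arylidene malonate
Product: 18 diallyl 3-(BnV)oxirane-2,2-dicarboxylate (racemic)
Conditions: t-BuOOH (in decane), DBU (cat.), CH2Cl2, 0 °C → rt
Reagents that add atoms: tert-butyl hydroperoxide, CC(C)(C)OO
Why: Weitz–Scheffer nucleophilic epoxidation of the doubly activated alkene, which should leave the isolated allyl double bonds alone; the donor–acceptor oxirane is acid-labile and is used after filtration through neutral alumina.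

Step 12
Reactants: 15 (E)-enol ether; 18 donor–acceptor oxirane
Product: 19 diallyl (3S,4R,5S)-5-(BnV)-3-(BOM-oxy)-4-[(benzyloxy)methyl]-3-[(ArS)methyl]oxolane-2,2-dicarboxylate
Conditions: Ni(ClO4)2·6H2O (10 mol%), ligand L (11 mol%), 4 Å MS, CH2Cl2, 30 °C; 18 (2 equiv)
Reagents that add atoms: none
Why: Chelation of the two ester carbonyls of 18 by the chiral divalent-nickel complex should trigger heterolysis of the oxirane C–C bond (push from the BnV ring, pull from the malonate) to a nickel-bound carbonyl ylide; the nucleophilic =CH carbon of the enol ether attacks the benzylic ylide carbon and the resulting oxocarbenium carbon is captured by the malonate carbon, a polarity-matched, asynchronous formal [3+2] cycloaddition that makes C4–C5 and C2–C3 in one operation. The closest known reaction type is the Lewis-acid-catalysed (also chiral N,N'-dioxide/nickel-catalysed) [3+2] cycloaddition of aryl oxiranyl diesters or diketones with vinyl ethers, alkynes and aldehydes through C–C cleavage; the partner here is a trisubstituted acyclic enol ether. The oxolane is closed as the second bond-forming event, by 5-exo-trig attack of the malonate carbon on the exocyclic oxocarbenium (suprafacial on the alkene if the two events merge). C3 and C4 take their relative configuration (C3–O trans to the C4 CH2OBn group, arylmethyl cis to it) from the E-geometry of 15; C5 is set by the ylide holding its aryl group outward while the enol ether approaches with H and OBOM endo and both CH2 groups exo, which places the aryl group trans to the C4 substituent and cis to the C3 oxygen. The absolute sense comes from the ligand-shielded face of the nickel-bound ylide, the remote side-chain centres being bystanders; regiochemistry is fixed by polarity, the mild ligand-buffered Lewis acid should spare the BOM acetals, benzyl ethers and allylic ether, and a two-fold excess of racemic 18 covers both convergence through the planar ylide and kinetic resolution.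

Step 13
Reactants: 19 oxolane-2,2-dicarboxylate
Product: 21 (3S,4R,5S)-5-(BnV)-3-(BOM-oxy)-4-[(benzyloxy)methyl]-3-[(ArS)methyl]oxolane-2-carboxylic acid (C2 epimers), via oxolane-2,2-dicarboxylic acid 20 (not isolated)
Conditions: Pd(PPh3)4 (5 mol%), HCO2H, Et3N, 1,4-dioxane, rt → 90 °C
Reagents that add atoms: none
Why: Tsuji deallylation–decarboxylation: zerovalent palladium ionises both allyl esters, formate reduces the π-allyl units to propene, and the α-alkoxy malonic acid loses one CO2 on warming, a path that does not depend on attack at the hindered carbonyl groups; the C2 configuration is irrelevant because C2 becomes CH2.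

Step 14
Reactants: 21 oxolane-2-carboxylic acid
Product: 23 (3S,4R,5S)-5-(BnV)-3-(BOM-oxy)-4-[(benzyloxy)methyl]-3-[(ArS)methyl]oxolane, via Barton ester 22 (not isolated)
Conditions: N-hydroxypyridine-2-thione, DCC, DMAP (cat.), CH2Cl2, rt, dark; then t-BuSH, hν (tungsten lamp), 15 °C
Reagents that add atoms: none
Why: Barton reductive decarboxylation: the thiohydroxamate ester fragments in a radical chain to an oxygen-stabilised C2 radical that takes hydrogen from the thiol, under neutral conditions compatible with the electron-rich arenes and all ethers.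

Step 15
Reactants: 23 fully protected oxolane
Product: 24 (3S,4R,5S)-5-(4-hydroxy-3-methoxyphenyl)-4-(hydroxymethyl)-3-[(4-{[(1R,2S)-1,3-dihydroxy-1-(4-hydroxy-3-methoxyphenyl)propan-2-yl]oxy}-3-methoxyphenyl)methyl]oxolan-3-ol
Conditions: H2 (1 atm), Pd/C (10 wt%), EtOAc/MeOH, rt
Reagents that add atoms: none
Why: Catalytic hydrogenolysis should cleave the two aryl benzyl ethers, the alkyl benzyl ether and the three BOM acetals (each losing toluene, then formaldehyde); under neutral conditions with short contact the ring benzylic ether and the benzylic carbinol, which react more slowly, should be kept.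

## Compound list

1 | methyl 2-(4-hydroxy-3-methoxyphenyl)acetate | COC(=O)Cc1ccc(O)c(OC)c1 | starting material
2 | (4S)-4-benzyl-3-(2-chloroacetyl)-1,3-oxazolidin-2-one | ClCC(=O)N1[C@@H](Cc2ccccc2)COC1=O | starting material
3 | methyl 2-[4-{2-[(4S)-4-benzyl-2-oxo-1,3-oxazolidin-3-yl]-2-oxoethoxy}-3-methoxyphenyl]acetate | COC(=O)Cc1ccc(OCC(=O)N2[C@@H](Cc3ccccc3)COC2=O)c(OC)c1 | intermediate
4 | 4-(benzyloxy)-3-methoxybenzaldehyde | O=Cc1ccc(OCc2ccccc2)c(OC)c1 | starting material
5 | trimethylsilyl ether of 6 | COc1cc([C@@H](O[Si](C)(C)C)[C@H](C(=O)N2[C@@H](Cc3ccccc3)COC2=O)Oc2ccc(CC(=O)OC)cc2OC)ccc1OCc1ccccc1 | intermediate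
6 | (4S)-4-benzyl-3-[(2R,3R)-3-(BnV)-3-hydroxy-2-{2-methoxy-4-(2-methoxy-2-oxoethyl)phenoxy}propanoyl]-1,3-oxazolidin-2-one | COc1cc([C@@H](O)[C@H](C(=O)N2[C@@H](Cc3ccccc3)COC2=O)Oc2ccc(CC(=O)OC)cc2OC)ccc1OCc1ccccc1 | intermediate
7 | methyl 2-[4-{[(1R,2S)-1-(BnV)-1,3-dihydroxypropan-2-yl]oxy}-3-methoxyphenyl]acetate | COc1cc([C@@H](O)[C@H](CO)Oc2ccc(CC(=O)OC)cc2OC)ccc1OCc1ccccc1 | intermediate
8 | methyl 2-(ArS)acetate | COc1cc([C@@H](OCOCc3ccccc3)[C@H](COCOCc3ccccc3)Oc2ccc(CC(=O)OC)cc2OC)ccc1OCc1ccccc1 | intermediate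
9 | 2-(ArS)acetic acid | COc1cc([C@@H](OCOCc3ccccc3)[C@H](COCOCc3ccccc3)Oc2ccc(CC(=O)O)cc2OC)ccc1OCc1ccccc1 | intermediate
10 | potassium 3-methoxy-3-oxopropanoate | COC(=O)CC(=O)[O-].[K+] | starting material
11 | 1-[2-(ArS)acetyl]imidazole | COc1cc([C@@H](OCOCc3ccccc3)[C@H](COCOCc3ccccc3)Oc2ccc(CC(=O)n3ccnc3)cc2OC)ccc1OCc1ccccc1 | intermediate
12 | methyl 4-(ArS)-3-oxobutanoate | COc1cc([C@@H](OCOCc3ccccc3)[C@H](COCOCc3ccccc3)Oc2ccc(CC(=O)CC(=O)OC)cc2OC)ccc1OCc1ccccc1 | intermediate
13 | methyl (2E)-4-(ArS)-3-(BOM-oxy)but-2-enoate | COc1cc([C@@H](OCOCc3ccccc3)[C@H](COCOCc3ccccc3)Oc2ccc(C/C(OCOCc3ccccc3)=C\C(=O)OC)cc2OC)ccc1OCc1ccccc1 | intermediate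
14 | (2E)-4-(ArS)-3-(BOM-oxy)but-2-en-1-ol | COc1cc([C@@H](OCOCc3ccccc3)[C@H](COCOCc3ccccc3)Oc2ccc(C/C(OCOCc3ccccc3)=C\CO)cc2OC)ccc1OCc1ccccc1 | intermediate
15 | (2E)-1-(benzyloxy)-3-(BOM-oxy)-4-(ArS)but-2-ene | COc1cc([C@@H](OCOCc3ccccc3)[C@H](COCOCc3ccccc3)Oc2ccc(C/C(OCOCc3ccccc3)=C\COCc3ccccc3)cc2OC)ccc1OCc1ccccc1 | intermediate
16 | diallyl malonate | C=CCOC(=O)CC(=O)OCC=C | starting material
17 | diallyl 2-[(BnV)methylidene]propanedioate | C=CCOC(=O)C(=Cc1ccc(OCc2ccccc2)c(OC)c1)C(=O)OCC=C | intermediate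
18 | diallyl 3-(BnV)oxirane-2,2-dicarboxylate (racemic) | C=CCOC(=O)C1(OC1c1ccc(OCc2ccccc2)c(OC)c1)C(=O)OCC=C | intermediate
19 | diallyl (3S,4R,5S)-5-(BnV)-3-(BOM-oxy)-4-[(benzyloxy)methyl]-3-[(ArS)methyl]oxolane-2,2-dicarboxylate | COc1cc([C@@H](OCOCc3ccccc3)[C@H](COCOCc3ccccc3)Oc2ccc(C[C@@]3(OCOCc5ccccc5)C(C(=O)OCC=C)(C(=O)OCC=C)O[C@H](c4ccc(OCc5ccccc5)c(OC)c4)[C@H]3COCc5ccccc5)cc2OC)ccc1OCc1ccccc1 | intermediate
20 | (3S,4R,5S)-5-(BnV)-3-(BOM-oxy)-4-[(benzyloxy)methyl]-3-[(ArS)methyl]oxolane-2,2-dicarboxylic acid | COc1cc([C@@H](OCOCc3ccccc3)[C@H](COCOCc3ccccc3)Oc2ccc(C[C@@]3(OCOCc5ccccc5)C(C(=O)O)(C(=O)O)O[C@H](c4ccc(OCc5ccccc5)c(OC)c4)[C@H]3COCc5ccccc5)cc2OC)ccc1OCc1ccccc1 | intermediate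
21 | (3S,4R,5S)-5-(BnV)-3-(BOM-oxy)-4-[(benzyloxy)methyl]-3-[(ArS)methyl]oxolane-2-carboxylic acid (C2 epimers) | COc1cc([C@@H](OCOCc3ccccc3)[C@H](COCOCc3ccccc3)Oc2ccc(C[C@@]3(OCOCc5ccccc5)C(C(=O)O)O[C@H](c4ccc(OCc5ccccc5)c(OC)c4)[C@H]3COCc5ccccc5)cc2OC)ccc1OCc1ccccc1 | intermediate
22 | 2-thioxopyridin-1(2H)-yl ester of 21 (Barton ester) | COc1cc([C@@H](OCOCc3ccccc3)[C@H](COCOCc3ccccc3)Oc2ccc(C[C@@]3(OCOCc5ccccc5)C(C(=O)On6ccccc6=S)O[C@H](c4ccc(OCc5ccccc5)c(OC)c4)[C@H]3COCc5ccccc5)cc2OC)ccc1OCc1ccccc1 | intermediate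
23 | (3S,4R,5S)-5-(BnV)-3-(BOM-oxy)-4-[(benzyloxy)methyl]-3-[(ArS)methyl]oxolane | COc1cc([C@@H](OCOCc3ccccc3)[C@H](COCOCc3ccccc3)Oc2ccc(C[C@@]3(OCOCc5ccccc5)CO[C@H](c4ccc(OCc5ccccc5)c(OC)c4)[C@H]3COCc5ccccc5)cc2OC)ccc1OCc1ccccc1 | intermediate
24 | (3S,4R,5S)-5-(4-hydroxy-3-methoxyphenyl)-4-(hydroxymethyl)-3-[(4-{[(1R,2S)-1,3-dihydroxy-1-(4-hydroxy-3-methoxyphenyl)propan-2-yl]oxy}-3-methoxyphenyl)methyl]oxolan-3-ol | COc1cc([C@@H](O)[C@H](CO)Oc2ccc(C[C@@]3(O)CO[C@H](c4ccc(O)c(OC)c4)[C@H]3CO)cc2OC)ccc1O | target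

## Step count and risks

Total steps: 15. Longest linear sequence: 13 steps (steps 1–9 and 12–15).

Steps most likely to fail:

1. Step 12. The Lewis acid may ionise the allylic ether or enol ether of 15 before cycloaddition. A long-lived zwitterion may lose the E-geometry before ring closure. The catalyst may control the face poorly on this hindered, trisubstituted enol ether.
Fallback (sets out from 13 and 4, comes back at 24): a non-stabilised carbonyl ylide is generated by fluoride-induced 1,3-elimination, a known route to oxolanes from acrylate-type alkenes. It is added to the electron-poor enoate 13, so no Lewis acid is present and C2 arrives as CH2. Aldehyde 4 is acetalised with (trimethylsilyl)methanol (cat. TsOH, toluene, Dean–Stark) to 4-(benzyloxy)-3-methoxybenzaldehyde bis[(trimethylsilyl)methyl] acetal F1. Acetyl chloride converts it into the α-chloro ether 4-(benzyloxy)-1-{chloro[(trimethylsilyl)methoxy]methyl}-2-methoxybenzene F2. CsF in MeCN in the presence of 13 should generate the ylide, and its concerted suprafacial cycloaddition (CH2 terminus to the hindered β-carbon, E-geometry retained) should give the oxolane methyl ester F3. LiBH4 in THF reduces the ester to the primary alcohol F4, and hydrogenolysis as in step 15 gives 24. This ylide is achiral and uncatalysed, so the two core diastereomers (opposite oxolane sense, same side chain) would have to be separated by chromatography at F3.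

2. Step 2. The magnesium enolate of an α-aryloxy imide may give too little anti-selectivity or the opposite facial sense, and retro-aldol may compete before silylation.
Fallback (sets out from 1, comes back at 7): the antipodal catalogue imide (4R)-4-benzyl-3-(2-chloroacetyl)-1,3-oxazolidin-2-one F5 alkylates 1 (K2CO3, NaI, acetone) to the (4R)-aryloxyacetyl imide F6. Its dibutylboron enolate (Bu2BOTf, i-Pr2NEt, CH2Cl2, −78 °C) adds to 4 to give the Evans syn-aldol adduct F7, which has the correct centre at the aryloxy carbon. Mitsunobu inversion of the benzylic carbinol (4-nitrobenzoic acid, PPh3, DIAD, THF) gives the 4-nitrobenzoate F8. NaBH4 in THF/H2O followed by K2CO3 in MeOH removes the auxiliary and the ester to give 7.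

3. Step 7. C-alkylation may compete, or a chelated enolate may give the Z-enol ether.
Fallback (sets out from 12, comes back at 13): stereocontrol is moved from the alkylation to a thermodynamic equilibration. The chelated sodium enolate of 12 (NaH, THF, no HMPA) is alkylated with BOMCl to methyl (2Z)-4-(ArS)-3-(BOM-oxy)but-2-enoate F9, alone or mixed with 13. The material is then equilibrated with catalytic PhSH/AIBN in benzene at 80 °C (reversible thiyl-radical addition) to 13, which is expected to be the more stable isomer because its alkoxy group lies trans to the ester.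

Further compounds
F1 | step 12 | 4-(benzyloxy)-3-methoxybenzaldehyde bis[(trimethylsilyl)methyl] acetal | C[Si](C)(C)COC(OC[Si](C)(C)C)c1ccc(OCc2ccccc2)c(OC)c1
F2 | step 12 | 4-(benzyloxy)-1-{chloro[(trimethylsilyl)methoxy]methyl}-2-methoxybenzene | C[Si](C)(C)COC(Cl)c1ccc(OCc2ccccc2)c(OC)c1
F3 | step 12 | methyl ester at C4 of (3S,4R,5S)-5-(BnV)-3-(BOM-oxy)-3-[(ArS)methyl]oxolane (CO2Me in place of CH2OBn of 23) | COc1cc([C@@H](OCOCc3ccccc3)[C@H](COCOCc3ccccc3)Oc2ccc(C[C@@]3(OCOCc5ccccc5)CO[C@H](c4ccc(OCc5ccccc5)c(OC)c4)[C@H]3C(=O)OC)cc2OC)ccc1OCc1ccccc1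
F4 | step 12 | [(3S,4R,5S)-5-(BnV)-3-(BOM-oxy)-3-[(ArS)methyl]oxolan-4-yl]methanol (numbering as in 23) | COc1cc([C@@H](OCOCc3ccccc3)[C@H](COCOCc3ccccc3)Oc2ccc(C[C@@]3(OCOCc5ccccc5)CO[C@H](c4ccc(OCc5ccccc5)c(OC)c4)[C@H]3CO)cc2OC)ccc1OCc1ccccc1
F5 | step 2 | (4R)-4-benzyl-3-(2-chloroacetyl)-1,3-oxazolidin-2-one | ClCC(=O)N1[C@H](Cc2ccccc2)COC1=O
F6 | step 2 | methyl 2-[4-{2-[(4R)-4-benzyl-2-oxo-1,3-oxazolidin-3-yl]-2-oxoethoxy}-3-methoxyphenyl]acetate | COC(=O)Cc1ccc(OCC(=O)N2[C@H](Cc3ccccc3)COC2=O)c(OC)c1
F7 | step 2 | (4R)-4-benzyl-3-[(2R,3S)-3-(BnV)-3-hydroxy-2-{2-methoxy-4-(2-methoxy-2-oxoethyl)phenoxy}propanoyl]-1,3-oxazolidin-2-one | COc1cc([C@H](O)[C@H](C(=O)N2[C@H](Cc3ccccc3)COC2=O)Oc2ccc(CC(=O)OC)cc2OC)ccc1OCc1ccccc1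
F8 | step 2 | (1R,2R)-3-[(4R)-4-benzyl-2-oxo-1,3-oxazolidin-3-yl]-1-(BnV)-2-{2-methoxy-4-(2-methoxy-2-oxoethyl)phenoxy}-3-oxopropyl 4-nitrobenzoate | COc1cc([C@@H](OC(=O)c3ccc(cc3)[N+](=O)[O-])[C@H](C(=O)N2[C@H](Cc3ccccc3)COC2=O)Oc2ccc(CC(=O)OC)cc2OC)ccc1OCc1ccccc1
F9 | step 7 | methyl (2Z)-4-(ArS)-3-(BOM-oxy)but-2-enoate | COc1cc([C@@H](OCOCc3ccccc3)[C@H](COCOCc3ccccc3)Oc2ccc(C/C(OCOCc3ccccc3)=C/C(=O)OC)cc2OC)ccc1OCc1ccccc1
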